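(The data are calculated on assumed constants; noise was put on by code.)

Early times are where the two earlier runs can first be set side by side.

common to all: solid substrate 20 mM; free catalyst 0.20 mM
- winter: second substrate 5 mM; coupling partner 18 mM; capture agent 1 mM; temperature 12 °C; run made earlier
- midnight: second substrate 15 mM; coupling partner 18 mM; capture agent 1 mM; temperature 29 °C; run made earlier
- delta: second substrate 20.0 mM; coupling partner 18.0 mM; capture agent 1.00 mM; at 5 °C until 8.0 h, from then on at 35 °C; time 25 h
- eta: second substrate 6.00 mM; coupling partner 18.0 mM; capture agent 1.00 mM; at 5 °C throughout; time 25 h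

- winter (time / h: target / %): 1.50: 1.1; 5.00: 4.2; 8.00: 5.3; 15.0: 14.2; 20.0: 22.5; 25.0: 28.0
- midnight (time / h: target / %): 1.33: 0; 2.50: 3.2; 4.00: 4.4; 5.00: 5.6; 6.00: 6.5; 8.00: 9.5

(standard deviation of a reading: 1 percentage point)

- which of the two ends with the higher amount of target, in percent of the solid substrate charged ("neither" if they lie within 2 percentage points) (delta / eta / neither)
- target at the end, in percent of the solid substrate charged, delta
- target at the end, in percent of the solid substrate charged, eta

- solid substrate is a solid; its amount is given per volume of the solution
- at the start none of the solid substrate is in solution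
- what has only dissolved of solid substrate counts as not reacted

What do the readings at 8.00 h show? The winter run stands at 5.3 % of target and the midnight run at 9.5 %, a factor of 1.79.

Is that factor the effect of warmth? I cannot say. Midnight is warmer, but its [second substrate] is also higher, at 15 mM against 5 mM. The two settings moved together.

What can you promise without a rate? A ceiling. Suppose each target takes one solid substrate and one coupling partner. Coupling partner is then the limiting reagent, since its charge of 18.0 mM lies below the 20 mM of solid substrate. That gives 90.0 %. I call this the coupling budget: the coupling partner charged, as a percentage of the solid substrate charged.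

Is the budget a forecast of the yield? No. The readings show no coupling partner, so they cannot say whether something else spends it. The budget tells what there is to spend, not who spends it.

Then commit to numbers. Midnight's pace, carried over the warm 17.0 h of delta, gives 20.2 %. Eta is colder than winter, so as my own guess I take 0.5 of winter's last reading, 14.0 %. So I expect delta to end higher than eta.

The forecast also names delta, with 50 % for delta and 17 % for eta. On delta it says: “The cap is 90%, but the rate is uncertain.” Its delta stands above my figure.

The flask gives 30.9 % for delta and 19.0 % for eta, so delta ends higher, and the forecast stands 19 percentage points too high on delta.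

    starting material + free catalyst ⇌ catalyst intermediate A (K = 10900 L mol⁻¹, k = 284 L mol⁻¹ h⁻¹, Ea = 59.0 kJ mol⁻¹, ΔH = −13.0 kJ mol⁻¹)
    solid substrate ⇌ starting material, rate k2*(cs2 - [starting material]) while solid is left; crystals form when [starting material] > cs2 (solubility = 17.0 mM, k = 0.0281 h⁻¹)
    coupling partner + catalyst intermediate A → free catalyst + target (k = 2670 L mol⁻¹ h⁻¹, Ea = 37.0 kJ mol⁻¹)
    second substrate + free catalyst ⇌ catalyst intermediate B (K = 960 L mol⁻¹, k = 290 L mol⁻¹ h⁻¹, Ea = 41.0 kJ mol⁻¹, ΔH = −50.0 kJ mol⁻¹)
    catalyst intermediate A + capture agent → trapped intermediate (k = 130 L mol⁻¹ h⁻¹, Ea = 65.0 kJ mol⁻¹)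
    coupling partner + catalyst intermediate B → free catalyst + second product (k = 257 L mol⁻¹ h⁻¹, Ea = 45.0 kJ mol⁻¹)
    (constants at 5 °C)

In eta at 11.2 h, the step to target and the step to second product used coupling partner at a rate ratio of 1.0. In delta at the end, target held 6.18 mM of coupling partner and second product 10.6 mM, with 6.5 % of the charge left, so target reached 34.3 % of the budget of 90.0 %. The flask like eta but kept at 30 °C ended with 43.5 % of target, which is 48.3 % of the budget, beside 5.48 mM of second product and 21 % of its coupling partner left.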